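Start from a small charge: 0.20 M of electrophile stands against 0.300 M of nucleophile, with free base and protic impurity beside them. Two runs are in hand and two flasks are asked about.

| flask | electrophile | nucleophile | free base | protic impurity | remark | time |
|---|---|---|---|---|---|---|
| teal | 0.20 M | 0.30 M | 0.52 M | 0.10 M | run made earlier |  |
| violet | 0.20 M | 0.30 M | 0.71 M | 0.10 M | run made earlier |  |
| theta | 0.20 M | 0.300 M | 0.400 M | 0.100 M |  | 6.0 min |
| epsilon | 0.20 M | 0.300 M | 0.600 M | 0.100 M |  | 6.0 min |

| run | time / min | electrophile / % | target / % |
|---|---|---|---|
| teal | 0.500 | 65.5 | 18.9 |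
| teal | 1.00 | 47.8 | 28.6 |
| teal | 1.50 | 36.8 | 33.5 |
| teal | 2.00 | 29.1 | 36.3 |
| teal | 2.50 | 24.1 | 38.3 |
| teal | 3.00 | 19.8 | 38.9 |
| violet | 0.500 | 66.3 | 19.3 |
| violet | 1.00 | 48.3 | 28.1 |
| violet | 1.50 | 37.0 | 34.0 |
| violet | 2.00 | 29.0 | 36.6 |
| violet | 2.50 | 24.5 | 38.5 |
| violet | 3.00 | 20.0 | 39.5 |

(readings scatter by 0.3 percentage points)



- part of the electrophile that has reacted at the end, theta
- part of the electrophile that has reacted at the end, epsilon
- what raising the concentration of free base from its lowest to its highest value here does to the part of the electrophile that has reacted (changes below 5 percentage points count as none) (it rises / it falls / no change)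

Try the bench rule first. When a small charge meets a reagent in large excess, freeze that reagent's concentration and treat the decay as pseudo-first-order, with one constant. The first reading of teal gives 0.846 min⁻¹.

Now look for the border. The electrophile charge is 66.7 % of the nucleophile charge, which is no large excess, so do not freeze from the start. Freeze late instead. Teal and violet stand at 19.8 % and 20.0 % at 3.00 min, inside the scatter of 0.3 percentage points, though their free base differs, so pool them. The logarithm of their summed electrophile at 2.00 min over that at 3.00 min, per minute elapsed, reads 0.378 min⁻¹; call this the late decay constant.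

Carry the pooled reading forward to 6.0 min with it. That leaves 6.40 %, so my reckoning is 93.6 % reacted in both flasks. The early constant reads higher than the late one, so the decay has been slowing and my reckoning may lean high. Note the risk too: theta's 0.400 M lies below teal's 0.52 M.

The forecast stands a little lower, at 90 % for theta and 91 % for epsilon, with no change, and it starts from this: “Teal and violet are identical within scatter”.

Theta gives 91.8 % and epsilon 91.8 %, apart by 0.0088 points, so raising the free base gives no change by the margin of 5 points. Theta ends with 99.9 % of its free base still free, and the step to the salt of the base makes no difference to its answer. Now use the late constant on theta: from 20.0 % electrophile at 3.00 min it leaves 6.41 % at 6.0 min, and theta holds more, 8.17 %.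

    target ⇌ isomer of the product (K = 15.0, k = 0.00140 s⁻¹)
    nucleophile + acid set free ⇌ protonated nucleophile, settled at all times (K = 11000 L mol⁻¹)
    acid set free + free base ⇌ salt of the base (K = 8.90 L mol⁻¹, k = 2.50 L mol⁻¹ s⁻¹)
    electrophile + protic impurity → quenched substrate (k = 0.0710 L mol⁻¹ s⁻¹)
    electrophile + nucleophile → acid set free + target (k = 0.0310 L mol⁻¹ s⁻¹)

Read theta on to 10 min: from 8.17 %, the late constant leaves 1.80 %. The computed flask keeps 3.2 %, which is 96.8 % reacted.

(The readings come from a simulation for an exercise; scatter was added.)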